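The numbers are those of an exercise; no experiment stands behind them.

**The vessel.** The stirred vessel held solid substrate as a slurry under held gas, and target formed when dissolved substrate met reagent taken up from the gas.

solid substrate 20 mM; gas 2.5 mM (held); time 30 h

    solid product ⇌ target, rate k1*(cs1 - [target]) while solid is left; crystals form when [target] > cs1 (cs1 = 4.6 mM, k1 = 19 /h)
    dissolved substrate + reagent → target (k2 = 260 /M/h)
    reagent ⇌ dormant form (K3 = 9.6, k3 = 0.41 /h)
    solid substrate ⇌ dissolved substrate, rate k4*(cs4 - [dissolved substrate]) while solid is left; crystals form when [dissolved substrate] > cs4 (cs4 = 7.2 mM, k4 = 0.25 /h)
    reagent → side product (k5 = 1.9 /h)
    gas ⇌ reagent, rate k6*(csat - [reagent]) (k6 = 0.37 /h, csat = 2.5 mM)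

- for target the solid product is counted in
- as a solid, counted per litre of solution: solid substrate, solid product
- at the start none of reagent is dissolved
- at the start none of the solid substrate is in solution
- run time (flask): 30 h

- how much target and solid product together there is at 30 h, in percent of the solid substrate charged
- the change that raises the amount of target and solid product together at 30 h, in percent of the solid substrate charged most ("none" if none brings more than 2 percentage points) (south-west / west / north-west / north-east / none)
- amount of target and solid product together at 30 h, in percent of the solid substrate charged, after south-west

- south-west: doubling the solubility in step 1, all else as stated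
- west: doubling the saturation concentration of gas, all else as stated
- north-west: doubling the dissolution coefficient of step 1, all else as stated
- north-east: doubling the dissolution coefficient of step 4, all else as stated

**Pull number.** Reagent entered at 0.925 mM/h at most, and solid substrate dissolved at 1.80 mM/h at most. I called C = 0.699 the capture of reagent by dissolved substrate at its solubility, divided by reagent's three losses: to side product, to dormant form and back to gas. The pull number Φ = 0.211 is the coupling rate at solubility divided by the fastest dissolving. Time drops out, and Φ says what fraction dissolved substrate sits below its solubility.

**Reading it.** I therefore expected dissolved substrate near 5.68 mM, a capture share of 0.355, coupling at 0.329 mM/h and y, the target and solid product together at 30 h in percent of the charge, of 49.3%. That took 15.6 mM of the 20 mM charged, so I expected solid substrate to remain. One number was not quite enough: dissolved substrate started from nothing, with a time constant of 4.00 h, shorter than the run, so I held my y slightly high. Doubling Φ for west gave me 30 percentage points, against 4.1 points for north-east. Step 1 stands nowhere in Φ, so I put south-west at 49.3% too.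

**The forecast.** It gave 47.5%, west and 47.5%, holding that “The solid substrate holds dissolved substrate near a steady level”. Its y lay below mine.

**The run.** The flask gave 47.8%, west with 36 points, and 47.8%.

**What to watch.** In the flask, dissolved substrate stood at 28.7% of the charge at 15.0 h and 28.9% at 30.0 h, which is 5.78 mM against 5.68 mM from Φ, and at 15.0 h it was made 1.05 times faster than used up. The coupling rate from Φ gave 32.9% for the same flask read at 20 h, which still held 41.0% solid substrate and read 30.1%.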